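**Strategy.** The oxolane ring is cut at O1–C9 and C6–C7: hexanal brings O1 and C6, and a six-carbon epoxy mesylate carrying a 2-iodoallyl unit brings C7–C11. One Ni/Cr-mediated operation adds the C7 alkenylchromium to hexanal under ligand control and then lets the new C6 alkoxide displace the C9 mesylate with inversion, closing the ring (O1, C6, C7, C8, C9) as a 2,5-trans 3-methylene oxolane. The step exploits the 1,4-placement of the two ring carbons that flank O1. The exocyclic methylene is a masked C7 carbinol, and the surviving terminal epoxide later receives the oct-7-enyl tail at C11, which unveils the C10 hydroxyl.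

Key step: step 5

Remark on the chemistry: atom numbers follow the nonadec-18-ene chain (O1 ring oxygen, C6 and C9 ring carbons on O1, C7 ester carbon, C10 free carbinol). In step 5 the antipode of the oxazoline–sulfonamide ligand that delivers the (6S) carbinol is assumed; its sense of induction is not derived here and would be fixed by a small-scale trial.

Step 1
Reactants: 1 acrolein; 2 2,3-dibromoprop-1-ene
Product: 4 rac-5-bromohexa-1,5-dien-3-ol, via (2-bromoprop-2-en-1-yl)zinc bromide 3 (not isolated)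
Conditions: Zn, THF/sat. aq. NH4Cl, 0 °C to rt
Reagents that add atoms: none
Why: Barbier-type allylation in which zinc inserts only into the allylic C–Br bond of 2 and the allylzinc adds 1,2 to acrolein, the vinylic bromide staying intact; the carbinol centre is formed racemic on purpose.

Step 2
Reactants: 4 rac-5-bromohexa-1,5-dien-3-ol
Product: 5 rac-5-iodohexa-1,5-dien-3-ol
Conditions: NaI, CuI (cat.), trans-N,N'-dimethylcyclohexane-1,2-diamine (cat.), 1,4-dioxane, 110 °C
Reagents that add atoms: sodium iodide, [Na+].[I-]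
Why: Copper-catalysed vinylic halogen exchange (Finkelstein type) should turn the alkenyl bromide into the iodide needed for fast oxidative addition to nickel; no stereocentre is touched.

Step 3
Reactants: 5 rac-5-iodohexa-1,5-dien-3-ol
Product: 6 (1S)-3-iodo-1-[(2R)-oxiran-2-yl]but-3-en-1-ol
Conditions: Ti(OiPr)4, L-(+)-diisopropyl tartrate, t-BuOOH (0.45 equiv), 4 Å molecular sieves, CH2Cl2, −20 °C
Reagents that add atoms: tert-butyl hydroperoxide, CC(C)(C)OO
Why: Sharpless kinetic resolution, in which the (S)-alcohol should be epoxidised fast on its allylic vinyl group to the erythro (anti) epoxy alcohol, fixing C9 by selection and C10 by reagent control, while the (R)-alcohol and the electron-poor homoallylic iodoalkene stay untouched.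

Step 4
Reactants: 6 (1S)-3-iodo-1-[(2R)-oxiran-2-yl]but-3-en-1-ol
Product: 7 (1S)-3-iodo-1-[(2R)-oxiran-2-yl]but-3-en-1-yl methanesulfonate
Conditions: MsCl, Et3N, CH2Cl2, −10 °C
Reagents that add atoms: methanesulfonyl chloride, CS(=O)(=O)Cl
Why: Sulfonylation of the secondary alcohol with retention turns the C9 oxygen into the leaving group for the later inversion.

Step 5
Reactants: 7 (1S)-3-iodo-1-[(2R)-oxiran-2-yl]but-3-en-1-yl methanesulfonate; 8 hexanal
Product: 10 (2S,5R)-3-methylidene-5-[(2R)-oxiran-2-yl]-2-pentyloxolane, via hydroxy mesylate 9 (not isolated)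
Conditions: CrCl2 (cat.), chiral 2-(oxazolin-2-yl)aryl methanesulfonamide ligand (cat.), 1,8-bis(dimethylamino)naphthalene (cat.), NiCl2(2,9-dimethyl-1,10-phenanthroline) (cat.), Mn, Cp2ZrCl2, LiCl, MeCN, rt; then MeOH, K2CO3, rt (same flask)
Reagents that add atoms: none
Why: Nozaki–Hiyama–Kishi coupling followed in the same flask by Williamson etherification: zerovalent nickel inserts into the C7–I bond, transmetalation gives a C7 alkenyl species of trivalent chromium that adds to hexanal (C6–C7), and Cp2ZrCl2 takes over the alkoxide so that chromium turns over with Mn. The closest known reaction type is the Ni/Cr coupling of 2-iodoallyl sulfonates or chlorides with aldehydes followed by base-induced closure to 3-methylene oxolanes. After MeOH frees alcohol 9, carbonate promotes 5-exo-tet SN2 attack of O1 on C9, which closes the oxolane ring (O1–C9). C6 (S) is set by the chiral sulfonamide–oxazoline ligand on chromium, which fixes the face of hexanal; C9 (R) results from inversion of the (S)-mesylate, and C10 is carried through. The step needs insertion into the alkenyl iodide in the presence of mesylate and epoxide (secured by the much faster oxidative addition of the sp2 C–I bond) and mesylate displacement in preference to 6-exo opening of the epoxide at C10 (secured by the better leaving group and the faster five-membered closure).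

Step 6
Reactants: 10 (2S,5R)-3-methylidene-5-[(2R)-oxiran-2-yl]-2-pentyloxolane
Product: 12 (2S,5R)-5-[(2R)-oxiran-2-yl]-2-pentyloxolan-3-one, via secondary ozonide 11 (not isolated)
Conditions: O3, CH2Cl2, −78 °C; then PPh3, −78 °C to rt
Reagents that add atoms: ozone, [O-][O+]=O
Why: Ozonolysis of the only C=C bond (1,3-dipolar cycloaddition, cycloreversion, reduction of the ozonide by PPh3) should unmask the C7 ketone under neutral conditions that spare the epoxide and the enolisable C6 centre.

Step 7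
Reactants: 12 (2S,5R)-5-[(2R)-oxiran-2-yl]-2-pentyloxolan-3-one
Product: 13 (2S,3S,5R)-5-[(2R)-oxiran-2-yl]-2-pentyloxolan-3-ol
Conditions: LiBH(s-Bu)3, THF, −78 °C; then aq. NH4Cl
Reagents that add atoms: none
Why: The bulky hydride should attack the C7 carbonyl from the face opposite the adjacent C6 pentyl group (steric approach control), giving the 2,3-cis alcohol (C7, S) at a temperature where the epoxide is inert.

Step 8
Reactants: 13 (2S,3S,5R)-5-[(2R)-oxiran-2-yl]-2-pentyloxolan-3-ol; 14 hexadecanoyl chloride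
Product: 15 (2S,3S,5R)-5-[(2R)-oxiran-2-yl]-2-pentyloxolan-3-yl hexadecanoate
Conditions: pyridine, DMAP (cat.), CH2Cl2, 0 °C to rt
Reagents that add atoms: none
Why: Acylation of the only hydroxyl under nucleophilic catalysis installs the palmitate on the C7 oxygen with retention.

Step 9
Reactants: 15 (2S,3S,5R)-5-[(2R)-oxiran-2-yl]-2-pentyloxolan-3-yl hexadecanoate; 16 8-bromooct-1-ene
Product: 18 (2S,3S,5R)-5-[(1R)-1-hydroxydec-9-en-1-yl]-2-pentyloxolan-3-yl hexadecanoate, via oct-7-en-1-ylmagnesium bromide 17 (not isolated)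
Conditions: 16, Mg, THF, rt; then 15, CuI (cat.), THF, −40 to −20 °C; aq. NH4Cl
Reagents that add atoms: none
Why: Copper-catalysed SN2 opening of the terminal epoxide by the Grignard reagent at the unhindered C11 forms C11–C12 and frees the C10 hydroxyl with retention at C10, and it is run cold so that the ester is not attacked.

**Compound list**

1 | acrolein (prop-2-enal) | C=CC=O | starting material
2 | 2,3-dibromoprop-1-ene | C=C(Br)CBr | starting material
3 | (2-bromoprop-2-en-1-yl)zinc bromide | C=C(Br)C[Zn]Br | intermediate (not isolated)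
4 | rac-5-bromohexa-1,5-dien-3-ol | C=CC(O)CC(Br)=C | intermediate
5 | rac-5-iodohexa-1,5-dien-3-ol | C=CC(O)CC(I)=C | intermediate
6 | (1S)-3-iodo-1-[(2R)-oxiran-2-yl]but-3-en-1-ol | C=C(I)C[C@H](O)[C@H]1CO1 | intermediate
7 | (1S)-3-iodo-1-[(2R)-oxiran-2-yl]but-3-en-1-yl methanesulfonate | C=C(I)C[C@H](OS(C)(=O)=O)[C@H]1CO1 | intermediate
8 | hexanal | CCCCCC=O | starting material
9 | (1S,4S)-4-hydroxy-3-methylidene-1-[(2R)-oxiran-2-yl]nonyl methanesulfonate (zirconium alkoxide, drawn as the alcohol that MeOH releases) | CCCCC[C@H](O)C(=C)C[C@H](OS(C)(=O)=O)[C@H]1CO1 | intermediate (not isolated)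
10 | (2S,5R)-3-methylidene-5-[(2R)-oxiran-2-yl]-2-pentyloxolane | C1[C@@H](O1)[C@H]2CC(=C)[C@H](CCCCC)O2 | intermediate
11 | (6S,8R)-8-[(2R)-oxiran-2-yl]-6-pentyl-1,2,4,7-tetraoxaspiro[4.4]nonane (secondary ozonide, both configurations at the spiro carbon) | C1[C@@H](O1)[C@H]2CC3(OOCO3)[C@H](CCCCC)O2 | intermediate (not isolated)
12 | (2S,5R)-5-[(2R)-oxiran-2-yl]-2-pentyloxolan-3-one | C1[C@@H](O1)[C@H]2CC(=O)[C@H](CCCCC)O2 | intermediate
13 | (2S,3S,5R)-5-[(2R)-oxiran-2-yl]-2-pentyloxolan-3-ol | C1[C@@H](O1)[C@H]2C[C@H](O)[C@H](CCCCC)O2 | intermediate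
14 | hexadecanoyl chloride (palmitoyl chloride) | CCCCCCCCCCCCCCCC(Cl)=O | starting material
15 | (2S,3S,5R)-5-[(2R)-oxiran-2-yl]-2-pentyloxolan-3-yl hexadecanoate | C1[C@@H](O1)[C@H]2C[C@H](OC(=O)CCCCCCCCCCCCCCC)[C@H](CCCCC)O2 | intermediate
16 | 8-bromooct-1-ene | C=CCCCCCCBr | starting material
17 | oct-7-en-1-ylmagnesium bromide | C=CCCCCCC[Mg]Br | intermediate (not isolated)
18 | (2S,3S,5R)-5-[(1R)-1-hydroxydec-9-en-1-yl]-2-pentyloxolan-3-yl hexadecanoate | C=CCCCCCCC[C@@H](O)[C@H]1C[C@H](OC(=O)CCCCCCCCCCCCCCC)[C@H](CCCCC)O1 | target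

**Count.** Total steps: 9. Longest linear sequence: 9 steps (1 and 2 to 18); the Grignard reagent of step 9 is made and used in the flask.

**Steps most likely to fail, with fallbacks**

Step 5. The terminal epoxide may be opened by chloride in the Lewis-acidic coupling medium, or the new alkoxide may attack the epoxide (6-exo) instead of displacing the mesylate. The fallback removes the epoxide from the key step and rebuilds it afterwards; it sets out from 6 and returns at 10.
- Acetone with BF3·OEt2 (cat.) should convert the epoxide of 6 into the acetonide (1S)-1-[(4R)-2,2-dimethyl-1,3-dioxolan-4-yl]-3-iodobut-3-en-1-ol F1 (attack at the terminal carbon, C10 retained).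
- MsCl/Et3N should give (1S)-1-[(4R)-2,2-dimethyl-1,3-dioxolan-4-yl]-3-iodobut-3-en-1-yl methanesulfonate F2.
- The same Ni/Cr coupling with 8 should pass through the hydroxy mesylate (1S,4S)-1-[(4R)-2,2-dimethyl-1,3-dioxolan-4-yl]-4-hydroxy-3-methylidenenonyl methanesulfonate F3 (not isolated), which carbonate closes to (4R)-2,2-dimethyl-4-[(2R,5S)-4-methylidene-5-pentyloxolan-2-yl]-1,3-dioxolane F4.
- Aqueous AcOH should free the diol (1R)-1-[(2R,5S)-4-methylidene-5-pentyloxolan-2-yl]ethane-1,2-diol F5.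
- TsCl, Et3N and Bu2SnO (cat.) should give the primary sulfonate (2R)-2-hydroxy-2-[(2R,5S)-4-methylidene-5-pentyloxolan-2-yl]ethyl 4-methylbenzenesulfonate F6, and K2CO3 in MeOH closes the epoxide to 10.

Step 9. The Grignard reagent may add to the palmitate carbonyl in competition with epoxide opening. The fallback places the organometallic step before the acylation; it sets out from 13 and returns at 18.
- Et3SiCl/imidazole should give triethyl{[(2S,3S,5R)-5-[(2R)-oxiran-2-yl]-2-pentyloxolan-3-yl]oxy}silane F7.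
- Reagent 17 with CuI (cat.) should open the epoxide to (1R)-1-[(2R,4S,5S)-5-pentyl-4-(triethylsilyloxy)oxolan-2-yl]dec-9-en-1-ol F8.
- t-BuMe2SiOTf/2,6-lutidine should give tert-butyldimethyl{[(1R)-1-[(2R,4S,5S)-5-pentyl-4-(triethylsilyloxy)oxolan-2-yl]dec-9-en-1-yl]oxy}silane F9.
- Pyridinium tosylate in MeOH should remove only the triethylsilyl group to give (2S,3S,5R)-5-[(1R)-1-(tert-butyldimethylsilyloxy)dec-9-en-1-yl]-2-pentyloxolan-3-ol F10.
- Acylation with 14 should give (2S,3S,5R)-5-[(1R)-1-(tert-butyldimethylsilyloxy)dec-9-en-1-yl]-2-pentyloxolan-3-yl hexadecanoate F11, and HF·pyridine in THF frees 18.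

Step 2. The copper-catalysed halogen exchange may stall, or the heat-sensitive dienol may decompose at the temperature it needs. The fallback replaces it by halogen–lithium exchange on a protected alcohol; it sets out from 4 and returns at 5.
- t-BuMe2SiCl/imidazole should give rac-[(5-bromohexa-1,5-dien-3-yl)oxy](tert-butyl)dimethylsilane F12.
- t-BuLi in Et2O at −78 °C should give the alkenyllithium rac-{4-[(tert-butyldimethylsilyl)oxy]hexa-1,5-dien-2-yl}lithium F13 (not isolated).
- I2 should trap it as rac-tert-butyl[(5-iodohexa-1,5-dien-3-yl)oxy]dimethylsilane F14, and Bu4NF returns 5.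

**Further compounds**

F1 | step 5 | (1S)-1-[(4R)-2,2-dimethyl-1,3-dioxolan-4-yl]-3-iodobut-3-en-1-ol | C=C(I)C[C@H](O)[C@H]1COC(C)(C)O1
F2 | step 5 | (1S)-1-[(4R)-2,2-dimethyl-1,3-dioxolan-4-yl]-3-iodobut-3-en-1-yl methanesulfonate | C=C(I)C[C@H](OS(C)(=O)=O)[C@H]1COC(C)(C)O1
F3 | step 5 | (1S,4S)-1-[(4R)-2,2-dimethyl-1,3-dioxolan-4-yl]-4-hydroxy-3-methylidenenonyl methanesulfonate | CCCCC[C@H](O)C(=C)C[C@H](OS(C)(=O)=O)[C@H]1COC(C)(C)O1
F4 | step 5 | (4R)-2,2-dimethyl-4-[(2R,5S)-4-methylidene-5-pentyloxolan-2-yl]-1,3-dioxolane | C1OC(C)(C)O[C@H]1[C@H]2CC(=C)[C@H](CCCCC)O2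
F5 | step 5 | (1R)-1-[(2R,5S)-4-methylidene-5-pentyloxolan-2-yl]ethane-1,2-diol | OC[C@@H](O)[C@H]1CC(=C)[C@H](CCCCC)O1
F6 | step 5 | (2R)-2-hydroxy-2-[(2R,5S)-4-methylidene-5-pentyloxolan-2-yl]ethyl 4-methylbenzenesulfonate | Cc1ccc(cc1)S(=O)(=O)OC[C@@H](O)[C@H]1CC(=C)[C@H](CCCCC)O1
F7 | step 9 | triethyl{[(2S,3S,5R)-5-[(2R)-oxiran-2-yl]-2-pentyloxolan-3-yl]oxy}silane | C1[C@@H](O1)[C@H]2C[C@H](O[Si](CC)(CC)CC)[C@H](CCCCC)O2
F8 | step 9 | (1R)-1-[(2R,4S,5S)-5-pentyl-4-(triethylsilyloxy)oxolan-2-yl]dec-9-en-1-ol | C=CCCCCCCC[C@@H](O)[C@H]1C[C@H](O[Si](CC)(CC)CC)[C@H](CCCCC)O1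
F9 | step 9 | tert-butyldimethyl{[(1R)-1-[(2R,4S,5S)-5-pentyl-4-(triethylsilyloxy)oxolan-2-yl]dec-9-en-1-yl]oxy}silane | C=CCCCCCCC[C@@H](O[Si](C)(C)C(C)(C)C)[C@H]1C[C@H](O[Si](CC)(CC)CC)[C@H](CCCCC)O1
F10 | step 9 | (2S,3S,5R)-5-[(1R)-1-(tert-butyldimethylsilyloxy)dec-9-en-1-yl]-2-pentyloxolan-3-ol | C=CCCCCCCC[C@@H](O[Si](C)(C)C(C)(C)C)[C@H]1C[C@H](O)[C@H](CCCCC)O1
F11 | step 9 | (2S,3S,5R)-5-[(1R)-1-(tert-butyldimethylsilyloxy)dec-9-en-1-yl]-2-pentyloxolan-3-yl hexadecanoate | C=CCCCCCCC[C@@H](O[Si](C)(C)C(C)(C)C)[C@H]1C[C@H](OC(=O)CCCCCCCCCCCCCCC)[C@H](CCCCC)O1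
F12 | step 2 | rac-[(5-bromohexa-1,5-dien-3-yl)oxy](tert-butyl)dimethylsilane | C=CC(O[Si](C)(C)C(C)(C)C)CC(Br)=C
F13 | step 2 | rac-{4-[(tert-butyldimethylsilyl)oxy]hexa-1,5-dien-2-yl}lithium | C=CC(O[Si](C)(C)C(C)(C)C)CC([Li])=C
F14 | step 2 | rac-tert-butyl[(5-iodohexa-1,5-dien-3-yl)oxy]dimethylsilane | C=CC(O[Si](C)(C)C(C)(C)C)CC(I)=C
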